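A nucleophile that has taken up acid cannot attack the electrophile, so each product can cost a flask two nucleophiles.

| flask | electrophile | nucleophile | free base | remark | time |
|---|---|---|---|---|---|
| west | 0.30 M | 0.39 M | 0.095 M | run made earlier |  |
| south-east | 0.30 M | 0.39 M | 0.22 M | run made earlier |  |
| north | 0.16 M | 0.39 M | 0.24 M | run made earlier |  |
| birch | 0.30 M | 0.390 M | 0.240 M |  | 2.5 min |
| oak | 0.10 M | 0.390 M | 0.150 M |  | 2.5 min |

| run | time / s | product / % | electrophile / % |
|---|---|---|---|
| west | 10.0 | 50.8 | 44.5 |
| west | 25.0 | 69.7 | 31.2 |
| west | 50.0 | 75.3 | 24.9 |
| west | 80.0 | 78.8 | 20.6 |
| south-east | 10.0 | 56.1 | 45.6 |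
| south-east | 15.0 | 66.0 | 35.1 |
| south-east | 30.0 | 76.8 | 22.4 |
| south-east | 80.0 | 86.6 | 13.3 |
| north | 10.0 | 66.3 | 34.4 |
| north | 15.0 | 77.4 | 23.4 |
| north | 30.0 | 90.8 | 9.6 |
| north | 80.0 | 100.3 | 0.6 |

(standard deviation of a reading: 1 percentage point)

- the winner by amount of product, in percent of the electrophile charged; "neither" if no more than 2 percentage points parts them (birch / oak / neither)
- how much product is there at the end, in percent of the electrophile charged: birch
- how much product is there at the end, in percent of the electrophile charged: oak

- the numbers in the tables scatter by 1 percentage point (one standard deviation)
- candidate steps: electrophile + nucleophile -> acid set free + product; nucleophile + acid set free <-> protonated nucleophile; acid set free + free base <-> salt of the base; free base <-> dormant form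

Each product uses one nucleophile and sets free one acid, and any acid beyond the free base takes a second nucleophile. With every acid bound, the nucleophile used up and the whole charge of free base taking acid, product stops at (c(nucleophile) + c(free base))/2. I call this the acid ceiling, 105% of the electrophile charged for birch. West has a ceiling of 80.8% and read 78.8% at 80.0 s. South-east has a ceiling of 102% but read 86.6% at 80.0 s, so I take it that part of its base was not binding acid.

That gives two extremes. Counting the base in full, oak's ceiling is 270%. Counting it as nothing, birch's ceiling falls to 65.0% and oak's to 195%, which is still above full conversion. The electrophile is therefore oak's limiting reagent. North's readings show its electrophile halving every 11.7 s between the middle two, and at that pace oak's 2.5 min holds 12.8 half-lives, so I expect full conversion in oak.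

Birch's ceiling lies between 65.0% and 105%, and birch's charge differs from south-east's by 0.0200 M of free base, so I read birch from south-east. South-east's readings show its electrophile halving every 66.5 s late on. Carrying that tail on to 2.5 min gives me 93.6% for birch.

The forecast names oak as the winner, with 91% (87% to 95%) for birch and 100% (98% to 101%) for oak, holding that “the base is not fully effective”. Its birch figure is lower than mine.

The flasks give 93.1% in birch and >99.9% in oak, so oak wins.

    electrophile + nucleophile → acid set free + product (k = 0.368 M⁻¹ s⁻¹)
    nucleophile + acid set free ⇌ protonated nucleophile, settled at all times (K = 1660 M⁻¹)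
    acid set free + free base ⇌ salt of the base, settled at all times (K = 1500 M⁻¹)
    free base ⇌ dormant form (K = 0.600, k = 0.00678 s⁻¹)

In birch the electrophile's half-life by the first step alone at the charged amounts is 0.080 min, shorter than the relaxation half-life of free base and dormant form, 0.639 min. Birch's product stands at 93.1% at the asked time and at 99.9% after 25.0 min, under its ceiling of 105%. The neighbour of birch charged with 0.096 M of free base has a ceiling of 81.0%. Its computed product is 82.1%, with 0.0185 M of acid set free standing unbound, which the ceiling counted as bound.

All runs were computed with made-up constants.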